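## Retrosynthetic overview
1. Rings A, B and C and the (2R) centre come intact from (+)-catechin 1, handled as its tetrabenzyl ether 2. The acyl ring comes with syringic acid 3. No ring is formed in the route.
2. Key disconnection: the C3–O(ester) bond, made with inversion (3S to 3R). O3 of 2 becomes a leaving group (phosphinite 4, phosphonium salt 5) and is displaced by the carboxylate oxygen of 3, giving the 2,3-cis ester 6.
3. Last disconnection: the four O–benzyl bonds of 6. Hydrogenolysis gives target 7 (2R,3R).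

Assumption: commercial (+)-catechin hydrate has the natural (2R,3S) configuration and is dried by toluene azeotrope before use. The drying is not counted as a step.

## Route

Step 1
Reactants: 1 (+)-catechin
Product: 2 5,7,3',4'-tetra-O-benzyl-(+)-catechin (2R,3S)
Conditions: BnBr (4.4 eq), K2CO3 (5 eq), DMF, argon, 0 °C to rt, 36 h
Reagents that add atoms: benzyl bromide, BrCc1ccccc1
Why: In this Williamson ether synthesis K2CO3 deprotonates only the four phenols (pKa about 9–10) and not the secondary 3-OH, which stays free, and the low temperature and exclusion of oxygen avoid quinone-methide epimerisation at C2, so both stereocentres are carried over unchanged.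

Step 2
Reactants: 2 5,7,3',4'-tetra-O-benzyl-(+)-catechin; 3 syringic acid
Product: 6 5,7,3',4'-tetra-O-benzyl derivative of the target (2R,3R), via catechinyl diphenylphosphinite 4 (not isolated), via phosphonium syringate ion pair 5 (not isolated)
Conditions: Ph2PCl (1.1 eq), Et3N (1.15 eq), DMAP (0.1 eq), THF, 0 °C to rt, filter under argon, concentrate; then 3 (1.3 eq), 2,6-dimethyl-1,4-benzoquinone (1.1 eq), CH2Cl2/THF 5:1 (0.5 M), 0 °C to rt
Reagents that add atoms: chlorodiphenylphosphine, ClP(c1ccccc1)c1ccccc1 (PPh2 of 4 and 5); 2,6-dimethyl-1,4-benzoquinone, CC1=CC(=O)C=C(C)C1=O (aryloxy group of 5); both leave again before 6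
Why: Proposed new method: stereoinvertive C3–O acyloxylation of a flavan-3-ol by a phosphinite/quinone oxidation–reduction condensation, in which the P–O bond is made first (4), the quinone then oxidises trivalent phosphorus in the presence of acid 3 to the aryloxy(alkoxy)phosphonium salt 5 whose only counter-ion is the syringate, and this tight ion pair collapses by SN2 attack of the carboxylate oxygen on C3 anti to the departing phosphinate, so that 3S becomes 3R (2,3-cis) while C2 is untouched; substitution should beat E2 to the flav-3-ene and 1,2-shifts of ring B or O1 because no hydrazide or other free base is present, the medium is weakly polar and concentrated, the diequatorial half-chair of 5 has no antiperiplanar C4–H, the axial approach to C3 meets no 1,3-diaxial substituent (O1 and C4a carry none), all Ph2PCl is consumed before 3 is added, and the CO2H of 3 (pKa about 4) is engaged long before its hindered 4-OH (pKa about 9); the closest known reaction types are the Mukaiyama oxidation–reduction condensation of alkoxydiphenylphosphines with carboxylic acids (inversion even at menthyl and tertiary carbinol centres) and the chemoselective Mitsunobu esterification of unprotected phenolic acids, neither of which has been shown at C3 of a flavan-3-ol, where azodicarboxylate Mitsunobu conditions are prone to elimination.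

Step 3
Reactants: 6 5,7,3',4'-tetra-O-benzyl derivative of the target
Product: 7 target (2R,3R)
Conditions: H2 (1 atm), Pd(OH)2/C (20 wt%), THF/MeOH 1:1, rt; filter through Celite under argon
Reagents that add atoms: none
Why: Catalytic hydrogenolysis cleaves the four aryl benzyl ethers under neutral conditions, whereas the C3–O ester bond is not benzylic, the cyclic C2–O1 ether survives as it does in the related 3-O-gallate series, and nothing present can epimerise C2 or move the acyl group, so both stereocentres are kept.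

## Compound list
1 | (+)-catechin, (2R,3S)-2-(3,4-dihydroxyphenyl)chroman-3,5,7-triol | O[C@H]1Cc2c(O)cc(O)cc2O[C@@H]1c1ccc(O)c(O)c1 | starting material
2 | 5,7,3',4'-tetra-O-benzyl-(+)-catechin, (2R,3S)-5,7-bis(benzyloxy)-2-[3,4-bis(benzyloxy)phenyl]chroman-3-ol | O[C@H]1Cc2c(OCc3ccccc3)cc(OCc3ccccc3)cc2O[C@@H]1c1ccc(OCc2ccccc2)c(OCc2ccccc2)c1 | intermediate
3 | syringic acid, 4-hydroxy-3,5-dimethoxybenzoic acid | COc1cc(C(=O)O)cc(OC)c1O | starting material
4 | (2R,3S)-5,7-bis(benzyloxy)-2-[3,4-bis(benzyloxy)phenyl]chroman-3-yl diphenylphosphinite | c1ccccc1P(c1ccccc1)O[C@H]1Cc2c(OCc3ccccc3)cc(OCc3ccccc3)cc2O[C@@H]1c1ccc(OCc2ccccc2)c(OCc2ccccc2)c1 | intermediate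
5 | [(2R,3S)-tetra-O-benzylcatechin-3-yloxy](4-hydroxy-3,5-dimethylphenoxy)diphenylphosphonium 4-hydroxy-3,5-dimethoxybenzoate | Cc1cc(O[P+](c2ccccc2)(c2ccccc2)O[C@H]2Cc3c(OCc4ccccc4)cc(OCc4ccccc4)cc3O[C@@H]2c2ccc(OCc3ccccc3)c(OCc3ccccc3)c2)cc(C)c1O.COc1cc(C([O-])=O)cc(OC)c1O | intermediate
6 | (2R,3R)-5,7-bis(benzyloxy)-2-[3,4-bis(benzyloxy)phenyl]chroman-3-yl 4-hydroxy-3,5-dimethoxybenzoate | COc1cc(C(=O)O[C@@H]2Cc3c(OCc4ccccc4)cc(OCc4ccccc4)cc3O[C@@H]2c2ccc(OCc3ccccc3)c(OCc3ccccc3)c2)cc(OC)c1O | intermediate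
7 | (2R,3R)-2-(3,4-dihydroxyphenyl)-5,7-dihydroxychroman-3-yl 4-hydroxy-3,5-dimethoxybenzoate | COc1cc(C(=O)O[C@@H]2Cc3c(O)cc(O)cc3O[C@@H]2c2ccc(O)c(O)c2)cc(OC)c1O | target

## Step count
Total steps: 3. Longest linear sequence: 3 (1 to 2 to 6 to 7).

## Steps most likely to fail

**Step 2 (the proposed new step, highest risk).**
- Failure modes:
  - E2 from the diaxial conformer of 5, giving the flav-3-ene.
  - Ionisation with a 1,2-shift of ring B or of O1.
  - Attack of the carboxylate at phosphorus, giving the 2,3-trans ester with retention.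
- Check: the cis product shows H-2 as a broad singlet (J2,3 below 2 Hz); the trans ester shows J2,3 of about 6–8 Hz.
- Fallback (known chemistry only): it sets out from 2 and comes back to the route at 7. Compound 2 is oxidised with Dess–Martin periodinane (CH2Cl2, rt) to (2R)-5,7,3',4'-tetrakis(benzyloxy)flavan-3-one F1. LiBH(s-Bu)3 (LiBr, THF, −78 °C) reduces this from the face opposite ring B to 5,7,3',4'-tetra-O-benzyl-(−)-epicatechin F2. Steglich esterification (DCC, DMAP, CH2Cl2) with commercial 4-(benzyloxy)-3,5-dimethoxybenzoic acid F3 gives the penta-O-benzyl derivative of the target, F4. H2 over Pd(OH)2/C then removes all five benzyl groups to give 7.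

**Step 1.**
- Failure modes: C-benzylation at C6/C8 of the phloroglucinol ring, air oxidation of the polyphenolate, and incomplete benzylation.
- Fallback: it sets out from 1 and comes back at 2, and it never exposes a free polyphenolate. Ac2O/pyridine gives penta-O-acetyl-(+)-catechin F5. NaH, H2O (about 4 eq) and BnCl in DMF at 0 °C release the aryl acetates one at a time and benzylate each phenoxide as it forms. The much slower aliphatic acetate keeps O3 masked, which gives 3-O-acetyl-5,7,3',4'-tetra-O-benzyl-(+)-catechin F6. Catalytic K2CO3 in MeOH/THF removes the 3-O-acetate to give 2.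

**Step 3.**
- Failure modes: poisoning of the palladium by traces of phosphorus species from step 2, stalled partial debenzylation, and hydrogenolytic opening of C2–O1.
- Fallback: it replaces reductive deprotection by fluoride-labile groups, sets out from 1 and comes back at 7. TBSCl (4.5 eq) and imidazole in DMF give 5,7,3',4'-tetra-O-TBS-(+)-catechin F7, with the 3-OH left free. The step 2 protocol carries this through tetra-O-TBS-catechin-3-yl diphenylphosphinite F8 and tetra-O-TBS-catechinyloxyphosphonium syringate ion pair F9 to the 5,7,3',4'-tetra-O-TBS derivative of the target, F10. Et3N·3HF in THF/MeCN at 0 °C to rt then frees the four phenols to give 7.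

## Further compounds
F1 | step 2 | (2R)-5,7,3',4'-tetrakis(benzyloxy)flavan-3-one | O=C1Cc2c(OCc3ccccc3)cc(OCc3ccccc3)cc2O[C@@H]1c1ccc(OCc2ccccc2)c(OCc2ccccc2)c1
F2 | step 2 | 5,7,3',4'-tetra-O-benzyl-(−)-epicatechin (2R,3R) | O[C@@H]1Cc2c(OCc3ccccc3)cc(OCc3ccccc3)cc2O[C@@H]1c1ccc(OCc2ccccc2)c(OCc2ccccc2)c1
F3 | step 2 | 4-(benzyloxy)-3,5-dimethoxybenzoic acid | COc1cc(C(=O)O)cc(OC)c1OCc1ccccc1
F4 | step 2 | penta-O-benzyl derivative of the target (2R,3R) | COc1cc(C(=O)O[C@@H]2Cc3c(OCc4ccccc4)cc(OCc4ccccc4)cc3O[C@@H]2c2ccc(OCc3ccccc3)c(OCc3ccccc3)c2)cc(OC)c1OCc1ccccc1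
F5 | step 1 | penta-O-acetyl-(+)-catechin (2R,3S) | CC(=O)O[C@H]1Cc2c(OC(C)=O)cc(OC(C)=O)cc2O[C@@H]1c1ccc(OC(C)=O)c(OC(C)=O)c1
F6 | step 1 | 3-O-acetyl-5,7,3',4'-tetra-O-benzyl-(+)-catechin (2R,3S) | CC(=O)O[C@H]1Cc2c(OCc3ccccc3)cc(OCc3ccccc3)cc2O[C@@H]1c1ccc(OCc2ccccc2)c(OCc2ccccc2)c1
F7 | step 3 | 5,7,3',4'-tetra-O-TBS-(+)-catechin (2R,3S) | O[C@H]1Cc2c(O[Si](C)(C)C(C)(C)C)cc(O[Si](C)(C)C(C)(C)C)cc2O[C@@H]1c1ccc(O[Si](C)(C)C(C)(C)C)c(O[Si](C)(C)C(C)(C)C)c1
F8 | step 3 | tetra-O-TBS-catechin-3-yl diphenylphosphinite (2R,3S) | c1ccccc1P(c1ccccc1)O[C@H]1Cc2c(O[Si](C)(C)C(C)(C)C)cc(O[Si](C)(C)C(C)(C)C)cc2O[C@@H]1c1ccc(O[Si](C)(C)C(C)(C)C)c(O[Si](C)(C)C(C)(C)C)c1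
F9 | step 3 | tetra-O-TBS-catechinyloxyphosphonium syringate ion pair (2R,3S) | Cc1cc(O[P+](c2ccccc2)(c2ccccc2)O[C@H]2Cc3c(O[Si](C)(C)C(C)(C)C)cc(O[Si](C)(C)C(C)(C)C)cc3O[C@@H]2c2ccc(O[Si](C)(C)C(C)(C)C)c(O[Si](C)(C)C(C)(C)C)c2)cc(C)c1O.COc1cc(C([O-])=O)cc(OC)c1O
F10 | step 3 | 5,7,3',4'-tetra-O-TBS derivative of the target (2R,3R) | COc1cc(C(=O)O[C@@H]2Cc3c(O[Si](C)(C)C(C)(C)C)cc(O[Si](C)(C)C(C)(C)C)cc3O[C@@H]2c2ccc(O[Si](C)(C)C(C)(C)C)c(O[Si](C)(C)C(C)(C)C)c2)cc(OC)c1O
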